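The route rests on cutting ring C of the flavanone at O1–C2 and C3–C4, so that C2–C3 comes from a styrene and ring A arrives as a salicylaldehyde acetal. The feature used is that ring C is fused to ring A through a phenolic oxygen (O1) and a benzylic carbon (C4) whose ketone can be stored as a 4-methoxy group. One chiral-acid-catalysed hetero-[4+2] of the derived methoxy ortho-quinone methide with 4-(benzyloxy)styrene forms both bonds, closes ring C and sets C2. The precursor is a 2-(dimethoxymethyl)phenol carrying one free OH, methyl ethers on the future O5 and O7, and the benzyl-protected 2-hydroxybenzyl group at the future C6.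

Key step: step 8

Remarks on the chemistry
- Assumption: the target is the (2R) enantiomer as drawn in the SMILES. The sense of induction of the chiral phosphoramide with an alkoxy-substituted methide cannot be predicted safely, so the (R)-catalyst is written and its antipode would be used if the first run points to (2S).
- Ring A is kept mirror-symmetric until the formyl group is introduced, and the precursor has a single free phenol. Formylation and ring closure therefore have no regiochemical alternative.
- The C4 epimers of 14 should be pooled only after each has been shown to be (2R), because a (2S,4R) epimer would lead to the enantiomer of ketone 16.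
- Acetal 10 should be kept over a trace of Et3N, not chromatographed on silica, and added slowly to excess styrene, because its free ring position (the future C8) can attack its own carbenium ion.

Step 1
Reactants: 1 4-hydroxy-2,6-dimethoxybenzaldehyde
Product: 2 4-[(tert-butyldimethylsilyl)oxy]-2,6-dimethoxybenzaldehyde
Conditions: TBSCl, imidazole, DMF, rt
Reagents that add atoms: tert-butyldimethylsilyl chloride, CC(C)(C)[Si](C)(C)Cl
Why: Imidazole-promoted silylation of the phenol (silyl ether formation) removes the acidic OH, which as a para-phenoxide would quench the Grignard reagent and deactivate the aldehyde.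

Step 2
Reactants: 2 4-[(tert-butyldimethylsilyl)oxy]-2,6-dimethoxybenzaldehyde; 3 1-(benzyloxy)-2-bromobenzene
Product: 5 [2-(benzyloxy)phenyl]{4-[(tert-butyldimethylsilyl)oxy]-2,6-dimethoxyphenyl}methanol (racemic), via aryl Grignard reagent 4 (not isolated)
Conditions: Mg, THF, rt; then 2, 0 °C to rt; aq NH4Cl
Reagents that add atoms: none
Why: Grignard addition of the aryl magnesium bromide, formed by magnesium insertion into 3, to the aldehyde of 2 should give the diaryl carbinol; its new stereocentre forms as a racemate and is removed in step 3.

Step 3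
Reactants: 5 [2-(benzyloxy)phenyl]{4-[(tert-butyldimethylsilyl)oxy]-2,6-dimethoxyphenyl}methanol
Product: 6 {4-[2-(benzyloxy)benzyl]-3,5-dimethoxyphenoxy}(tert-butyl)dimethylsilane
Conditions: Et3SiH, TFA, CH2Cl2, 0 °C
Reagents that add atoms: none
Why: Ionic hydrogenation, in which TFA ionises the carbinol to a diarylmethyl cation stabilised by the three ring oxygens and Et3SiH transfers hydride to it, while aryl silyl and benzyl ethers should tolerate brief cold acid.

Step 4
Reactants: 6 {4-[2-(benzyloxy)benzyl]-3,5-dimethoxyphenoxy}(tert-butyl)dimethylsilane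
Product: 7 4-[2-(benzyloxy)benzyl]-3,5-dimethoxyphenol
Conditions: n-Bu4NF, THF, 0 °C; aq NH4Cl
Reagents that add atoms: none
Why: Fluoride-induced desilylation of the aryl silyl ether is driven by the Si–F bond and leaves benzyl and methyl ethers untouched.

Step 5
Reactants: 7 4-[2-(benzyloxy)benzyl]-3,5-dimethoxyphenol
Product: 8 3-[2-(benzyloxy)benzyl]-6-hydroxy-2,4-dimethoxybenzaldehyde
Conditions: MgCl2, Et3N, (CH2O)n, MeCN, reflux; 1 M HCl work-up
Reagents that add atoms: paraformaldehyde (as formaldehyde), C=O
Why: Magnesium-mediated ortho-formylation of a phenol (Casnati–Skattebøl reaction), in which the magnesium phenoxide delivers formaldehyde to the adjacent carbon and a second formaldehyde oxidises the benzylic alkoxide; the two ortho positions are equivalent and the para position is blocked, so only one aldehyde can form.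

Step 6
Reactants: 8 3-[2-(benzyloxy)benzyl]-6-hydroxy-2,4-dimethoxybenzaldehyde; 9 trimethyl orthoformate
Product: 10 4-[2-(benzyloxy)benzyl]-2-(dimethoxymethyl)-3,5-dimethoxyphenol
Conditions: 9 (excess), MeOH, pyridinium p-toluenesulfonate (cat.), 40 °C; then Et3N, evaporate, no silica
Reagents that add atoms: methanol, CO (co-solvent that exchanges with the methoxy groups supplied by 9)
Why: Acid-catalysed acetalisation driven by the orthoformate as dehydrating agent (it ends as methyl formate); quenching with Et3N before concentration should preserve the acid-labile, electron-rich acetal with its phenol free.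

Step 7
Reactants: 11 4-(benzyloxy)benzaldehyde
Product: 12 4-(benzyloxy)styrene
Conditions: Ph3PCH3Br, KOt-Bu, THF, 0 °C to rt
Reagents that add atoms: methyltriphenylphosphonium bromide, C[P+](c1ccccc1)(c1ccccc1)c1ccccc1.[Br-]
Why: Wittig methylenation of a non-enolisable aryl aldehyde with the unstabilised ylide is reliable and tolerates the benzyl ether.

Step 8
Reactants: 10 4-[2-(benzyloxy)benzyl]-2-(dimethoxymethyl)-3,5-dimethoxyphenol; 12 4-(benzyloxy)styrene
Product: 14 (2R,4R)-6-[2-(benzyloxy)benzyl]-2-[4-(benzyloxy)phenyl]-4,5,7-trimethoxychroman (2,4-cis), via methoxy ortho-quinone methide 13 (not isolated)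
Conditions: (R)-3,3'-bis(2,4,6-triisopropylphenyl)-1,1'-binaphthyl-2,2'-diyl N-triflylphosphoramide (10 mol%), 12 (3 equiv), 5 Å MS, toluene, −40 °C, slow addition of 10; then Et3N
Reagents that add atoms: none
Why: Proposed new method: the strongly acidic chiral phosphoramide protonates one acetal oxygen of 10, methanol leaves, and the resulting 2-hydroxyaryl methoxycarbenium ion (the O-protonated form of methide 13) stays hydrogen-bonded through its phenolic OH to the chiral anion, after which the CH2 terminus of 12 attacks C4 and the phenolic oxygen captures the developing para-benzyloxybenzyl cation at C2 in an asynchronous inverse-demand hetero-[4+2] that restores the aromaticity of ring A. The closest known reaction types are the N-triflylphosphoramide-catalysed enantioselective [4+2] cycloadditions of aryl-substituted ortho-quinone methides with styrenes and the achiral acid-promoted cycloadditions of salicylaldehyde acetals with alkenes to 4-alkoxychromans; new here is enantiocontrol with an alkoxy-substituted methide. Ring C (six-membered) is closed by the [4+2] mode itself, with C3–C4 leading and O1–C2 following inside one ion pair. C4 is set by the face of the carbenium ion that the bound chiral anion leaves open, and C2 is set relative to C4 by an endo placement of the styrene aryl group, which should give the 2,4-cis adduct. The step needs regioselectivity (aryl at C2), secured by the polarity of the para-alkoxystyrene, and a single mode of ring closure, secured by the single free phenol of 10. It also needs ionisation of the acetal in preference to the product ether, which rests on the greater stability of the oxocarbenium ion and is supported by low temperature, slow addition and sieves that bind methanol.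

Step 9
Reactants: 14 (2R,4R)-6-[2-(benzyloxy)benzyl]-2-[4-(benzyloxy)phenyl]-4,5,7-trimethoxychroman
Product: 15 (2R)-6-[2-(benzyloxy)benzyl]-2-[4-(benzyloxy)phenyl]-5,7-dimethoxychroman-4-ol (mixture of C4 epimers)
Conditions: 0.1 M aq HCl, THF, 0 °C, high dilution; then aq NaHCO3
Reagents that add atoms: water, O
Why: SN1 hydrolysis of a benzylic ether, in which the C4 cation stabilised by O1 and the 5- and 7-methoxy groups forms under dilute acid and is captured by the large excess of water; C2 is not involved, and the C4 configuration does not matter because it is oxidised next.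

Step 10
Reactants: 15 (2R)-6-[2-(benzyloxy)benzyl]-2-[4-(benzyloxy)phenyl]-5,7-dimethoxychroman-4-ol
Product: 16 (R)-6-[2-(benzyloxy)benzyl]-2-[4-(benzyloxy)phenyl]-5,7-dimethoxychroman-4-one
Conditions: Dess–Martin periodinane, NaHCO3, CH2Cl2, 0 °C to rt
Reagents that add atoms: none
Why: Dess–Martin oxidation of the secondary benzylic alcohol under bicarbonate buffering gives the ketone without acid or base strong enough to open ring C, so C2 should be retained and both C4 epimers converge.

Step 11
Reactants: 16 (R)-6-[2-(benzyloxy)benzyl]-2-[4-(benzyloxy)phenyl]-5,7-dimethoxychroman-4-one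
Product: 17 (R)-5-hydroxy-6-(2-hydroxybenzyl)-2-(4-hydroxyphenyl)-7-methoxychroman-4-one, (+)-methylphelligrin A
Conditions: BCl3, C6HMe5, CH2Cl2, −78 to 0 °C; then H2O
Reagents that add atoms: none
Why: Lewis-acid ether cleavage with BCl3, in which boron chelated between the C4 carbonyl and the peri 5-methoxy group cleaves that methyl ether selectively over the 7-methoxy group; the two aryl benzyl ethers are cleaved cold with pentamethylbenzene trapping the benzyl cation away from the nucleophilic C8 position.

Compound list
1 | 4-hydroxy-2,6-dimethoxybenzaldehyde | COc1cc(O)cc(OC)c1C=O | starting material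
2 | 4-[(tert-butyldimethylsilyl)oxy]-2,6-dimethoxybenzaldehyde | COc1cc(O[Si](C)(C)C(C)(C)C)cc(OC)c1C=O | intermediate
3 | 1-(benzyloxy)-2-bromobenzene | Brc1ccccc1OCc1ccccc1 | starting material
4 | [2-(benzyloxy)phenyl]magnesium bromide | Br[Mg]c1ccccc1OCc1ccccc1 | intermediate (not isolated)
5 | [2-(benzyloxy)phenyl]{4-[(tert-butyldimethylsilyl)oxy]-2,6-dimethoxyphenyl}methanol, racemic | COc1cc(O[Si](C)(C)C(C)(C)C)cc(OC)c1C(O)c1ccccc1OCc1ccccc1 | intermediate
6 | {4-[2-(benzyloxy)benzyl]-3,5-dimethoxyphenoxy}(tert-butyl)dimethylsilane | COc1cc(O[Si](C)(C)C(C)(C)C)cc(OC)c1Cc1ccccc1OCc1ccccc1 | intermediate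
7 | 4-[2-(benzyloxy)benzyl]-3,5-dimethoxyphenol | COc1cc(O)cc(OC)c1Cc1ccccc1OCc1ccccc1 | intermediate
8 | 3-[2-(benzyloxy)benzyl]-6-hydroxy-2,4-dimethoxybenzaldehyde | COc1cc(O)c(C=O)c(OC)c1Cc1ccccc1OCc1ccccc1 | intermediate
9 | trimethyl orthoformate | COC(OC)OC | starting material
10 | 4-[2-(benzyloxy)benzyl]-2-(dimethoxymethyl)-3,5-dimethoxyphenol | COC(OC)c1c(O)cc(OC)c(Cc2ccccc2OCc2ccccc2)c1OC | intermediate
11 | 4-(benzyloxy)benzaldehyde | O=Cc1ccc(OCc2ccccc2)cc1 | starting material
12 | 4-(benzyloxy)styrene | C=Cc1ccc(OCc2ccccc2)cc1 | intermediate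
13 | 4-[2-(benzyloxy)benzyl]-3,5-dimethoxy-6-(methoxymethylidene)cyclohexa-2,4-dien-1-one, methide geometry not defined | COC=C1C(=O)C=C(OC)C(Cc2ccccc2OCc2ccccc2)=C1OC | intermediate (not isolated)
14 | (2R,4R)-6-[2-(benzyloxy)benzyl]-2-[4-(benzyloxy)phenyl]-4,5,7-trimethoxychroman, 2,4-cis | COc1cc2c(c(OC)c1Cc1ccccc1OCc1ccccc1)[C@H](OC)C[C@H](c1ccc(OCc3ccccc3)cc1)O2 | intermediate
15 | (2R)-6-[2-(benzyloxy)benzyl]-2-[4-(benzyloxy)phenyl]-5,7-dimethoxychroman-4-ol, C4 epimers | COc1cc2c(c(OC)c1Cc1ccccc1OCc1ccccc1)C(O)C[C@H](c1ccc(OCc3ccccc3)cc1)O2 | intermediate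
16 | (R)-6-[2-(benzyloxy)benzyl]-2-[4-(benzyloxy)phenyl]-5,7-dimethoxychroman-4-one | COc1cc2c(c(OC)c1Cc1ccccc1OCc1ccccc1)C(=O)C[C@H](c1ccc(OCc3ccccc3)cc1)O2 | intermediate
17 | (R)-5-hydroxy-6-(2-hydroxybenzyl)-2-(4-hydroxyphenyl)-7-methoxychroman-4-one, (+)-methylphelligrin A | COc1cc2c(c(O)c1Cc1ccccc1O)C(=O)C[C@H](c1ccc(O)cc1)O2 | target

Total step count: 11. Longest linear sequence: 10 steps (steps 1–6 and 8–11; step 7 is the side branch).

Steps most likely to fail

Step 8. The chiral anion may give poor enantiofacial control at C2, in which case C4 epimers of opposite C2 configuration would merge into partly racemic ketone. The carbenium ion may also be consumed by Friedel–Crafts attack of the electron-rich ring A of a second molecule, the product ether may re-ionise, or the styrene may oligomerise under acid. The fallback uses known chemistry and makes the C2–aryl bond by asymmetric conjugate addition instead. It sets out from phenol 7. Friedel–Crafts C-acetylation ortho to the hydroxyl (Ac2O, BF3·OEt2, then aqueous hydrolysis of the boron chelate) should give 1-{3-[2-(benzyloxy)benzyl]-6-hydroxy-2,4-dimethoxyphenyl}ethan-1-one F1. Condensation with N,N-dimethylformamide dimethyl acetal should give the enaminone (E)-1-{3-[2-(benzyloxy)benzyl]-6-hydroxy-2,4-dimethoxyphenyl}-3-(dimethylamino)prop-2-en-1-one F2. Acid (HCl, CH2Cl2) should close it with loss of dimethylamine to the chromone 6-[2-(benzyloxy)benzyl]-5,7-dimethoxy-4H-chromen-4-one F3. An enantioselective 1,4-addition of 4-(benzyloxy)phenylboronic acid, catalysed by [Rh(OH)(cod)]2 with a chiral bisphosphine or by Pd(OCOCF3)2 with a chiral pyridine-oxazoline (ligand antipode chosen for 2R), should then deliver ketone 16. The route is rejoined at 16, before the final deprotection.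

Step 6. The aldehyde is deactivated by its internal hydrogen bond and two donor oxygens, so acetalisation may stall, and the free-phenol acetal may revert to the aldehyde during isolation. The fallback sets out from aldehyde 8 and masks the phenol while the acetal is made. Acetylation (Ac2O, pyridine) should give 4-[2-(benzyloxy)benzyl]-2-formyl-3,5-dimethoxyphenyl acetate F4, whose aldehyde is no longer hydrogen-bonded. Acetalisation (trimethyl orthoformate, MeOH, catalytic pyridinium p-toluenesulfonate, Et3N quench) should give 4-[2-(benzyloxy)benzyl]-2-(dimethoxymethyl)-3,5-dimethoxyphenyl acetate F5. Methanolysis of the acetate with K2CO3 in MeOH frees the phenol under basic conditions that cannot ionise the acetal. Neutralisation with pH 7 buffer returns the route to 10.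

Step 11. The Lewis acid may open ring C toward the chalcone and erode the C2 configuration, the peri methyl ether may be cleaved incompletely, or benzyl cations may alkylate ring A. The fallback separates the two tasks and sets out from ketone 16. Neutral hydrogenolysis (H2, Pd/C, EtOAc) should remove both benzyl ethers and give (R)-6-(2-hydroxybenzyl)-2-(4-hydroxyphenyl)-5,7-dimethoxychroman-4-one F6. A chelation-specific demethylation of the 5-methoxy group alone (AlCl3, MeCN, rt) then leads to target 17.

Further compounds
F1 | step 8 | 1-{3-[2-(benzyloxy)benzyl]-6-hydroxy-2,4-dimethoxyphenyl}ethan-1-one | COc1cc(O)c(C(C)=O)c(OC)c1Cc1ccccc1OCc1ccccc1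
F2 | step 8 | (E)-1-{3-[2-(benzyloxy)benzyl]-6-hydroxy-2,4-dimethoxyphenyl}-3-(dimethylamino)prop-2-en-1-one | COc1cc(O)c(C(=O)/C=C/N(C)C)c(OC)c1Cc1ccccc1OCc1ccccc1
F3 | step 8 | 6-[2-(benzyloxy)benzyl]-5,7-dimethoxy-4H-chromen-4-one | COc1cc2occc(=O)c2c(OC)c1Cc1ccccc1OCc1ccccc1
F4 | step 6 | 4-[2-(benzyloxy)benzyl]-2-formyl-3,5-dimethoxyphenyl acetate | COc1cc(OC(C)=O)c(C=O)c(OC)c1Cc1ccccc1OCc1ccccc1
F5 | step 6 | 4-[2-(benzyloxy)benzyl]-2-(dimethoxymethyl)-3,5-dimethoxyphenyl acetate | COC(OC)c1c(OC(C)=O)cc(OC)c(Cc2ccccc2OCc2ccccc2)c1OC
F6 | step 11 | (R)-6-(2-hydroxybenzyl)-2-(4-hydroxyphenyl)-5,7-dimethoxychroman-4-one | COc1cc2c(c(OC)c1Cc1ccccc1O)C(=O)C[C@H](c1ccc(O)cc1)O2
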